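**Plan**
- Numbering: oxolane O1, C2 (aryl ring A), C3 (CH2OH), C4 (CH2–aryl ring B), C5; ring C is the aryl of the glycerol side chain. Cuts: the side chain at its CH(OH)–CH(OAr) bond and at the ArO–CH bond; the core at C4–C5, at C2–C3 and at the alkene that later becomes C4–CH2(ring B).
- Enabling feature: O1–C5H2 is a masked formaldehyde acetal carbon, the CH2OH carbon on C3 is a reduced carboxyl standing 1,3 to O1, and C4–CH2–ring B is a reduced styrene. So O1, C5, one carboxyl oxygen, the carboxyl carbon, C3 and C2 can first form a six-membered 1,3-dioxan-4-one that carries the styrene on C3.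
- Forward: a Wittig reaction and an Evans syn aldol join the core pieces, and formaldehyde closes the hydroxy acid to the dioxanone. Acid then contracts this ring to the oxolane (a C–O bond is traded for C4–C5) while the freed carboxyl closes a temporary γ-lactone on the benzylic cation.
- The temporary benzylic lactone C–O bond is cut by ionic hydrogenation, the acid is reduced and the ring A phenol is freed; its tosylate is the helper that keeps C2–O1 inert to acid. The side chain follows by a second Evans syn aldol, LiBH4 reduction and hydrogenolysis.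
- Stereochemistry: C2 and C3 come from the (S)-oxazolidinone aldol, C4 from the obligatory cis fusion of the temporary lactone, and both side-chain centres (threo) from the (R)-oxazolidinone aldol.

Key step: step 7

Assumption: the benzylic carbon of the temporary lactone is drawn as the exo-aryl epimer expected under equilibrating conditions; this centre becomes CH2 one step later, so its configuration has no bearing on the route.

**Step 1**
Reactants: 1 4-(benzyloxy)-3-methoxybenzaldehyde; 2 (2-carboxyethyl)triphenylphosphonium bromide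
Product: 4 (E)-4-[4-(benzyloxy)-3-methoxyphenyl]but-3-enoic acid, via ylide carboxylate 3 (not isolated)
Conditions: NaN(SiMe3)2 (2.1 equiv), THF, −78 °C to rt; aq. HCl work-up
Reagents that add atoms: none
Why: Wittig olefination with the carboxylate-bearing ylide, which with aromatic aldehydes should give the styrene-conjugated (E)-β,γ-unsaturated acid; no stereocentre is formed.

**Step 2**
Reactants: 4 (E)-4-[4-(benzyloxy)-3-methoxyphenyl]but-3-enoic acid; 5 (S)-4-benzyl-1,3-oxazolidin-2-one
Product: 7 (S)-4-benzyl-3-{(E)-4-[4-(benzyloxy)-3-methoxyphenyl]but-3-enoyl}-1,3-oxazolidin-2-one, via mixed pivalic anhydride 6 (not isolated)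
Conditions: t-BuCOCl, Et3N, THF, −20 °C; then 5, LiCl, −20 °C to rt
Reagents that add atoms: none
Why: N-acylation of the oxazolidinone through the mixed anhydride needs no strong base, so the double bond should stay in conjugation with ring B.

**Step 3**
Reactants: 8 vanillin (4-hydroxy-3-methoxybenzaldehyde)
Product: 9 4-formyl-2-methoxyphenyl 4-methylbenzenesulfonate
Conditions: TsCl, Et3N, DMAP (cat.), CH2Cl2, 0 °C to rt
Reagents that add atoms: 4-methylbenzenesulfonyl chloride, Cc1ccc(cc1)S(=O)(=O)Cl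
Why: Sulfonylation of the phenol turns the para oxygen of ring A from a donor into an acceptor, which later keeps the benzylic C2–O1 bond inert to acid.

**Step 4**
Reactants: 7 the N-(4-arylbut-3-enoyl)oxazolidinone; 9 4-formyl-2-methoxyphenyl 4-methylbenzenesulfonate
Product: 12 (S)-4-benzyl-3-[(2S,3E)-4-[4-(benzyloxy)-3-methoxyphenyl]-2-{(S)-hydroxy[3-methoxy-4-(tosyloxy)phenyl]methyl}but-3-enoyl]-1,3-oxazolidin-2-one (syn aldol adduct), via boron dienolate 10 (not isolated), via boron aldolate 11 (not isolated)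
Conditions: Bu2BOTf (1.2 equiv), Et3N (1.4 equiv), CH2Cl2, −78 to 0 °C; 9, −78 to 0 °C; pH 7 buffer, MeOH, 30 % H2O2, 0 °C
Reagents that add atoms: none
Why: Evans syn aldol reaction in which the (Z)-boron dienolate reacts at its α-carbon through a closed chair transition state on the face away from the benzyl group of the (S)-auxiliary, setting the future C3 and C2 as the (2S,3S)-syn pair.

**Step 5**
Reactants: 12 the syn aldol adduct
Product: 14 (2S,3E)-4-[4-(benzyloxy)-3-methoxyphenyl]-2-{(S)-hydroxy[3-methoxy-4-(tosyloxy)phenyl]methyl}but-3-enoic acid, via lithium peroxycarboxylate 13 (not isolated)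
Conditions: LiOH, 30 % H2O2, THF/H2O, 0 °C; aq. Na2SO3; aq. HCl
Reagents that add atoms: hydrogen peroxide, OO
Why: Hydroperoxide cleavage of the N-acyloxazolidinone attacks the exocyclic carbonyl at 0 °C, where retro-aldol cleavage, α-epimerisation and loss of the aryl sulfonate should not compete.

**Step 6**
Reactants: 14 the β-hydroxy acid; 15 paraformaldehyde (formaldehyde source)
Product: 16 (5S,6S)-5-{(E)-2-[4-(benzyloxy)-3-methoxyphenyl]ethenyl}-6-[3-methoxy-4-(tosyloxy)phenyl]-1,3-dioxan-4-one (5,6-cis)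
Conditions: (CH2O)n (5 equiv), PPTS (10 mol %), 4 Å molecular sieves, 1,2-dichloroethane, 40 °C
Reagents that add atoms: none
Why: Acid-catalysed acetalisation of a β-hydroxy acid with formaldehyde to a 1,3-dioxan-4-one, in which the weak acid should reach the oxygen-trapped ring but not re-ionise the acylal; both stereocentres are untouched.

**Step 7**
Reactants: 16 the 1,3-dioxan-4-one
Product: 19 (3S,3aR,6S,6aS)-3-[4-(benzyloxy)-3-methoxyphenyl]-6-[3-methoxy-4-(tosyloxy)phenyl]tetrahydro-1H,3H-furo[3,4-c]furan-1-one, via oxocarbenium silyl ester 17 (not isolated), via benzylic cation 18 (not isolated)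
Conditions: Me3SiOTf (0.3 equiv), CH2Cl2 (0.02 M), −78 to 0 °C
Reagents that add atoms: none
Why: Proposed new method: Me3SiOTf silylates the carbonyl oxygen of the acylal 16, the carboxylate is the only competent leaving group of the O–CH2–O unit, and the ring opens to the oxocarbenium ion 17 (CH2=O+ on the benzylic oxygen); the inner carbon of the para-benzyloxystyrene attacks this CH2 carbon, so the C–O bond of the six-membered ring is traded for the C4–C5 bond of the five-membered oxolane, and the silyl ester then captures the benzylic cation 18 and releases Me3SiOTf, the whole being an isomerisation. The closest known reaction types are the acetal-initiated oxonium-Prins cyclisation of styrenes to tetrahydrofurans and the Lewis-acid [1,3] oxygen-to-carbon ring contraction of cyclic vinyl acetals; new is the use of a formaldehyde-derived 1,3-dioxan-4-one as the ring that contracts. The oxolane closes 5-exo-trig at the alkene (endo at the C=O+ bond) and the temporary lactone ring closes 5-exo-trig by oxygen attack on the quinoid cation. C2 and C3 are carried over unchanged from 16, the new C4 centre is controlled by the ring fusion, because only the cation whose arm is cis to the silyl ester can lactonise (a trans-fused bicyclo[3.3.0] lactone is too strained) while the trans cation can return by retro-Prins cleavage or by loss and regain of the C4 proton, and the lactone benzylic centre should settle as the exo-aryl epimer and is erased in step 8. Regioselective opening of the acetal is secured by the acyloxy leaving group, 5-exo attack instead of 6-endo closure or a 2-oxonia-Cope shift by the polarisation of the styrene through the para-benzyloxy group of ring B, and the integrity of the benzylic C2–O1 bond by the electron-withdrawing tosylate on ring A.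

**Step 8**
Reactants: 19 the bicyclic lactone
Product: 21 (2S,3S,4R)-4-[4-(benzyloxy)-3-methoxybenzyl]-2-[3-methoxy-4-(tosyloxy)phenyl]oxolane-3-carboxylic acid, via triethylsilyl ester 20 (not isolated)
Conditions: Et3SiH (3 equiv), Me3SiOTf (0.3 equiv), CH2Cl2, −20 to 0 °C; aqueous work-up at pH 3–4
Reagents that add atoms: none
Why: Ionic hydrogenation in which the silyl triflate ionises only the lactone C–O bond at the para-benzyloxybenzylic carbon and Et3SiH traps the cation as CH2, while the C2–O1 bond next to the tosyloxy-substituted ring A does not ionise and C2, C3 and C4 stay untouched.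

**Step 9**
Reactants: 21 the oxolane-3-carboxylic acid
Product: 22 4-{(2S,3R,4R)-4-[4-(benzyloxy)-3-methoxybenzyl]-3-(hydroxymethyl)oxolan-2-yl}-2-methoxyphenyl 4-methylbenzenesulfonate
Conditions: BH3·THF (2.5 equiv), THF, 0 °C to rt; aqueous work-up
Reagents that add atoms: none
Why: Chemoselective borane reduction of a carboxylic acid leaves the sulfonate and benzyl ether alone and avoids any basic medium that could epimerise C3 or open the ring by β-elimination.

**Step 10**
Reactants: 22 the tosylate alcohol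
Product: 23 4-{(2S,3R,4R)-4-[4-(benzyloxy)-3-methoxybenzyl]-3-(hydroxymethyl)oxolan-2-yl}-2-methoxyphenol
Conditions: KOH (5 equiv), MeOH/THF/H2O, 60 °C; aq. HCl to pH 6
Reagents that add atoms: none
Why: Alkaline hydrolysis of the aryl sulfonate by attack at sulfur is safe here because no base-sensitive stereocentre is left after step 9.

**Step 11**
Reactants: 24 (R)-4-benzyl-1,3-oxazolidin-2-one; 25 bromoacetyl bromide
Product: 27 (R)-4-benzyl-3-(2-bromoacetyl)-1,3-oxazolidin-2-one, via lithium oxazolidinide 26 (not isolated)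
Conditions: n-BuLi, THF, −78 °C; then 25, −78 °C
Reagents that add atoms: none
Why: N-acylation of the lithiated oxazolidinone by the acid bromide should be much faster at −78 °C than displacement of the alkyl bromide.

**Step 12**
Reactants: 23 the phenol; 27 the bromoacetyl imide
Product: 28 (R)-4-benzyl-3-(2-{4-[(2S,3R,4R)-4-[4-(benzyloxy)-3-methoxybenzyl]-3-(hydroxymethyl)oxolan-2-yl]-2-methoxyphenoxy}acetyl)-1,3-oxazolidin-2-one
Conditions: K2CO3, acetone, rt
Reagents that add atoms: none
Why: Williamson ether synthesis in which K2CO3 deprotonates only the phenol, whose phenoxide displaces the activated α-bromide while the primary alcohol stays untouched.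

**Step 13**
Reactants: 28 the aryloxyacetyl imide
Product: 29 the acetate of 28 at the C3 hydroxymethyl group
Conditions: Ac2O, pyridine, DMAP (cat.), CH2Cl2, 0 °C to rt
Reagents that add atoms: acetic anhydride, CC(=O)OC(C)=O
Why: Acetylation masks the primary alcohol against Bu2BOTf, and the acetate is chosen because it falls off in step 15 without a step of its own.

**Step 14**
Reactants: 29 the acetate imide; 1 4-(benzyloxy)-3-methoxybenzaldehyde
Product: 32 the (2R,3S)-syn aldol adduct, a 3-[4-(benzyloxy)-3-methoxyphenyl]-3-hydroxy-2-aryloxypropanoyl imide of the (R)-auxiliary, via boron enolate 30 (not isolated), via boron aldolate 31 (not isolated)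
Conditions: Bu2BOTf (1.2 equiv), Et3N (1.4 equiv), CH2Cl2, −78 to 0 °C; 1, −78 to 0 °C; pH 7 buffer, MeOH, 30 % H2O2, 0 °C
Reagents that add atoms: none
Why: Evans syn aldol reaction of a glycolate-type imide, in which the (Z)-boron enolate and the (R)-auxiliary set both new centres as (2R,3S) through the chair transition state, that is the threo side chain, while the remote core centres have no say.

**Step 15**
Reactants: 32 the side-chain aldol adduct
Product: 33 the di-O-benzyl ether of the target (benzyl on the phenols of rings B and C)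
Conditions: LiBH4 (5 equiv), MeOH (5 equiv), THF, 0 °C to rt
Reagents that add atoms: none
Why: Reductive cleavage of the N-acyloxazolidinone with LiBH4 gives the primary alcohol without touching the two new centres, and the same reagent reduces the acetate off.

**Step 16**
Reactants: 33 the di-O-benzyl ether
Product: 34 the target
Conditions: H2 (1 atm), Pd/C (10 wt %), EtOAc/EtOH, rt
Reagents that add atoms: none
Why: Hydrogenolysis of the two aryl benzyl ethers under neutral conditions should be much faster than cleavage of the benzylic alcohol or of the 2-aryloxolane C–O bond.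

**Compound list**
1 | 4-(benzyloxy)-3-methoxybenzaldehyde | O=Cc1ccc(OCc2ccccc2)c(OC)c1 | starting material
2 | (2-carboxyethyl)triphenylphosphonium bromide | OC(=O)CC[P+](c1ccccc1)(c1ccccc1)c1ccccc1.[Br-] | starting material
3 | sodium 3-(triphenylphosphoranylidene)propanoate | [Na+].[O-]C(=O)CC=P(c1ccccc1)(c1ccccc1)c1ccccc1 | intermediate
4 | (E)-4-[4-(benzyloxy)-3-methoxyphenyl]but-3-enoic acid | OC(=O)C/C=C/c1ccc(OCc2ccccc2)c(OC)c1 | intermediate
5 | (S)-4-benzyl-1,3-oxazolidin-2-one | O=C1N[C@@H](Cc2ccccc2)CO1 | starting material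
6 | mixed anhydride of 4 and pivalic acid | CC(C)(C)C(=O)OC(=O)C/C=C/c1ccc(OCc2ccccc2)c(OC)c1 | intermediate
7 | (S)-4-benzyl-3-{(E)-4-[4-(benzyloxy)-3-methoxyphenyl]but-3-enoyl}-1,3-oxazolidin-2-one | O=C(C/C=C/c1ccc(OCc2ccccc2)c(OC)c1)N1[C@@H](Cc2ccccc2)COC1=O | intermediate
8 | vanillin | O=Cc1ccc(O)c(OC)c1 | starting material
9 | 4-formyl-2-methoxyphenyl 4-methylbenzenesulfonate | O=Cc1ccc(OS(=O)(=O)c2ccc(C)cc2)c(OC)c1 | intermediate
10 | (Z)-dibutylboron dienolate of 7 | CCCCB(CCCC)O/C(=C\C=C\c1ccc(OCc2ccccc2)c(OC)c1)N1[C@@H](Cc2ccccc2)COC1=O | intermediate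
11 | dibutylboron aldolate of 12 | O=C(N1[C@@H](Cc2ccccc2)COC1=O)[C@@H](/C=C/c1ccc(OCc2ccccc2)c(OC)c1)[C@H](OB(CCCC)CCCC)c1ccc(OS(=O)(=O)c2ccc(C)cc2)c(OC)c1 | intermediate
12 | (2S,3S)-syn aldol adduct on the (S)-auxiliary | O=C(N1[C@@H](Cc2ccccc2)COC1=O)[C@@H](/C=C/c1ccc(OCc2ccccc2)c(OC)c1)[C@H](O)c1ccc(OS(=O)(=O)c2ccc(C)cc2)c(OC)c1 | intermediate
13 | lithium peroxycarboxylate of 14 | [Li+].[O-]OC(=O)[C@@H](/C=C/c1ccc(OCc2ccccc2)c(OC)c1)[C@H](O)c1ccc(OS(=O)(=O)c2ccc(C)cc2)c(OC)c1 | intermediate
14 | (2S,3E)-4-[4-(benzyloxy)-3-methoxyphenyl]-2-{(S)-hydroxy[3-methoxy-4-(tosyloxy)phenyl]methyl}but-3-enoic acid | OC(=O)[C@@H](/C=C/c1ccc(OCc2ccccc2)c(OC)c1)[C@H](O)c1ccc(OS(=O)(=O)c2ccc(C)cc2)c(OC)c1 | intermediate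
15 | paraformaldehyde (formaldehyde source) | C=O | starting material
16 | (5S,6S)-5-styryl-6-aryl-1,3-dioxan-4-one | O=C1OCO[C@H](c2ccc(OS(=O)(=O)c3ccc(C)cc3)c(OC)c2)[C@@H]1/C=C/c1ccc(OCc2ccccc2)c(OC)c1 | intermediate
17 | ring-opened oxocarbenium trimethylsilyl ester, triflate salt | C[Si](C)(C)OC(=O)[C@@H](/C=C/c1ccc(OCc2ccccc2)c(OC)c1)[C@H]([O+]=C)c1ccc(OS(=O)(=O)c2ccc(C)cc2)c(OC)c1.[O-]S(=O)(=O)C(F)(F)F | intermediate
18 | oxolane benzylic cation trimethylsilyl ester, triflate salt | C[Si](C)(C)OC(=O)[C@@H]1[C@@H](c2ccc(OS(=O)(=O)c3ccc(C)cc3)c(OC)c2)OC[C@@H]1[CH+]c1ccc(OCc2ccccc2)c(OC)c1.[O-]S(=O)(=O)C(F)(F)F | intermediate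
19 | (3S,3aR,6S,6aS)-furo[3,4-c]furan-1-one (oxolane fused to the temporary lactone) | O=C1O[C@H](c2ccc(OCc3ccccc3)c(OC)c2)[C@H]2CO[C@H](c3ccc(OS(=O)(=O)c4ccc(C)cc4)c(OC)c3)[C@@H]12 | intermediate
20 | triethylsilyl ester of 21 | CC[Si](CC)(CC)OC(=O)[C@@H]1[C@@H](c2ccc(OS(=O)(=O)c3ccc(C)cc3)c(OC)c2)OC[C@@H]1Cc1ccc(OCc2ccccc2)c(OC)c1 | intermediate
21 | (2S,3S,4R)-oxolane-3-carboxylic acid | OC(=O)[C@@H]1[C@@H](c2ccc(OS(=O)(=O)c3ccc(C)cc3)c(OC)c2)OC[C@@H]1Cc1ccc(OCc2ccccc2)c(OC)c1 | intermediate
22 | (2S,3R,4R)-3-(hydroxymethyl)oxolane, ring A tosylate | OC[C@@H]1[C@@H](c2ccc(OS(=O)(=O)c3ccc(C)cc3)c(OC)c2)OC[C@@H]1Cc1ccc(OCc2ccccc2)c(OC)c1 | intermediate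
23 | (2S,3R,4R)-3-(hydroxymethyl)oxolane, ring A phenol | OC[C@@H]1[C@@H](c2ccc(O)c(OC)c2)OC[C@@H]1Cc1ccc(OCc2ccccc2)c(OC)c1 | intermediate
24 | (R)-4-benzyl-1,3-oxazolidin-2-one | O=C1N[C@H](Cc2ccccc2)CO1 | starting material
25 | bromoacetyl bromide | O=C(Br)CBr | starting material
26 | lithium salt of 24 | [Li+].O=C1[N-][C@H](Cc2ccccc2)CO1 | intermediate
27 | (R)-4-benzyl-3-(2-bromoacetyl)-1,3-oxazolidin-2-one | O=C(CBr)N1[C@H](Cc2ccccc2)COC1=O | intermediate
28 | aryloxyacetyl imide | OC[C@@H]1[C@@H](c2ccc(OCC(=O)N3[C@H](Cc4ccccc4)COC3=O)c(OC)c2)OC[C@@H]1Cc1ccc(OCc2ccccc2)c(OC)c1 | intermediate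
29 | acetate of 28 | CC(=O)OC[C@@H]1[C@@H](c2ccc(OCC(=O)N3[C@H](Cc4ccccc4)COC3=O)c(OC)c2)OC[C@@H]1Cc1ccc(OCc2ccccc2)c(OC)c1 | intermediate
30 | (Z)-dibutylboron enolate of 29 | CC(=O)OC[C@@H]1[C@@H](c2ccc(O/C=C(\OB(CCCC)CCCC)N3[C@H](Cc4ccccc4)COC3=O)c(OC)c2)OC[C@@H]1Cc1ccc(OCc2ccccc2)c(OC)c1 | intermediate
31 | dibutylboron aldolate of 32 | CC(=O)OC[C@@H]1[C@@H](c2ccc(O[C@@H](C(=O)N3[C@H](Cc4ccccc4)COC3=O)[C@@H](OB(CCCC)CCCC)c3ccc(OCc4ccccc4)c(OC)c3)c(OC)c2)OC[C@@H]1Cc1ccc(OCc2ccccc2)c(OC)c1 | intermediate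
32 | (2R,3S)-syn aldol adduct on the (R)-auxiliary | CC(=O)OC[C@@H]1[C@@H](c2ccc(O[C@@H](C(=O)N3[C@H](Cc4ccccc4)COC3=O)[C@@H](O)c3ccc(OCc4ccccc4)c(OC)c3)c(OC)c2)OC[C@@H]1Cc1ccc(OCc2ccccc2)c(OC)c1 | intermediate
33 | di-O-benzyl ether of the target | OC[C@@H]1[C@@H](c2ccc(O[C@@H](CO)[C@@H](O)c3ccc(OCc4ccccc4)c(OC)c3)c(OC)c2)OC[C@@H]1Cc1ccc(OCc2ccccc2)c(OC)c1 | intermediate
34 | target CNP0226724.1 | COc1cc(C[C@H]2CO[C@H](c3ccc(O[C@@H](CO)[C@@H](O)c4ccc(O)c(OC)c4)c(OC)c3)[C@H]2CO)ccc1O | target

**Step count and risks**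
Total step count: 16. Longest linear sequence: 14 (steps 1, 2, 4–10, 12–16).

Steps most likely to fail:

1. **Step 7.**
   - What may go wrong: the opened acylal may re-close faster than the alkene attacks. The cationic intermediates may also be drained by oligomerisation of the electron-rich styrene or by a 2-oxonia-Cope shift.
   - Fallback (known chemistry, no ring contraction; sets out from 9 and 1, comes back at 22). Addition of CH2=CHMgBr to 9 would give racemic 1-[3-methoxy-4-(tosyloxy)phenyl]prop-2-en-1-ol F1.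
   - A Sharpless kinetic resolution (Ti(OiPr)4, D-(−)-diisopropyl tartrate, t-BuOOH) would epoxidise its (S)-enantiomer to the anti epoxy alcohol (R)-[3-methoxy-4-(tosyloxy)phenyl][(S)-oxiran-2-yl]methanol F2.
   - In parallel, 1 would be taken by a Horner–Wadsworth–Emmons reaction (triethyl phosphonoacetate, NaH) to ethyl (E)-3-[4-(benzyloxy)-3-methoxyphenyl]acrylate F3. iBu2AlH would then give (E)-3-[4-(benzyloxy)-3-methoxyphenyl]prop-2-en-1-ol F4, and PBr3 would give (E)-1-(benzyloxy)-4-(3-bromoprop-1-enyl)-2-methoxybenzene F5.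
   - Williamson etherification of F2 with F5 (NaH, THF) would give the epoxy cinnamyl ether of F2 F6.
   - Cp2TiCl (trivalent titanium, made from Cp2TiCl2 and Zn) would open the epoxide to the secondary radical at the future C3. This radical closes the oxolane 5-exo onto the cinnamyl double bond through a chair-like transition state (2,3-trans, 3,4-cis). Acidic work-up of the benzylic titanium species leads to 22.

2. **Step 6.**
   - What may go wrong: under acid the hemiacetal stage may ionise too early, the styrene may be protonated and lactonise, or formaldehyde may be lost again before the ring closes.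
   - Fallback (basic instead of acidic ring closure; sets out from 14, comes back at 16). Phase-transfer esterification of 14 with chloromethyl chlorosulfate (NaHCO3, Bu4NHSO4, CH2Cl2/H2O) would give the chloromethyl ester of 14 F7. Its β-hydroxy group would then close the ring by intramolecular O-alkylation (iPr2NEt, NaI cat., MeCN) to 16.

3. **Step 8.**
   - What may go wrong: the aryl benzyl ether of ring B may be lost under the Lewis-acidic conditions, or the lactone may ionise too slowly for clean hydride capture.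
   - Fallback (heterogeneous hydrogenolysis instead of ionic reduction; sets out from 19, comes back at 22). H2 over Pd/C in EtOAc/AcOH would cleave the benzylic ester C–O bond of the lactone together with the aryl benzyl ether. This gives (2S,3S,4R)-4-(4-hydroxy-3-methoxybenzyl)-2-[3-methoxy-4-(tosyloxy)phenyl]oxolane-3-carboxylic acid F8.
   - BnBr and K2CO3 in DMF at rt would give the benzyl ether benzyl ester of F8 F9, and LiBH4 would reduce the ester to 22.

**Further compounds**
F1 | step 7 | rac-1-[3-methoxy-4-(tosyloxy)phenyl]prop-2-en-1-ol | C=CC(O)c1ccc(OS(=O)(=O)c2ccc(C)cc2)c(OC)c1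
F2 | step 7 | (R)-[3-methoxy-4-(tosyloxy)phenyl][(S)-oxiran-2-yl]methanol | O[C@H](c1ccc(OS(=O)(=O)c2ccc(C)cc2)c(OC)c1)[C@@H]1CO1
F3 | step 7 | ethyl (E)-3-[4-(benzyloxy)-3-methoxyphenyl]acrylate | CCOC(=O)/C=C/c1ccc(OCc2ccccc2)c(OC)c1
F4 | step 7 | (E)-3-[4-(benzyloxy)-3-methoxyphenyl]prop-2-en-1-ol | OC/C=C/c1ccc(OCc2ccccc2)c(OC)c1
F5 | step 7 | (E)-1-(benzyloxy)-4-(3-bromoprop-1-enyl)-2-methoxybenzene | BrC/C=C/c1ccc(OCc2ccccc2)c(OC)c1
F6 | step 7 | epoxy cinnamyl ether of F2 | C(/C=C/c1ccc(OCc2ccccc2)c(OC)c1)O[C@H](c1ccc(OS(=O)(=O)c2ccc(C)cc2)c(OC)c1)[C@@H]1CO1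
F7 | step 6 | chloromethyl ester of 14 | ClCOC(=O)[C@@H](/C=C/c1ccc(OCc2ccccc2)c(OC)c1)[C@H](O)c1ccc(OS(=O)(=O)c2ccc(C)cc2)c(OC)c1
F8 | step 8 | (2S,3S,4R)-4-(4-hydroxy-3-methoxybenzyl)-2-[3-methoxy-4-(tosyloxy)phenyl]oxolane-3-carboxylic acid | OC(=O)[C@@H]1[C@@H](c2ccc(OS(=O)(=O)c3ccc(C)cc3)c(OC)c2)OC[C@@H]1Cc1ccc(O)c(OC)c1
F9 | step 8 | benzyl ether benzyl ester of F8 | O=C(OCc1ccccc1)[C@@H]1[C@@H](c2ccc(OS(=O)(=O)c3ccc(C)cc3)c(OC)c2)OC[C@@H]1Cc1ccc(OCc2ccccc2)c(OC)c1
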